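**Retrosynthetic overview**

- Feature: in the 1,2-dioxolane ring O1–O2–C3–C4–C5 both peroxy carbons are quaternary, each with one CH3 and one chain that starts with CH2 (CH2CO2H on C3, (CH2)10Ph on C5), and the two CH3 groups are trans. The core is therefore a C2-symmetric 3,5-dimethyl-1,2-dioxolane-3,5-diacetic acid with two homotopic arms.
- Target 16 ⇒ ester 15 ⇒ alkene 14 ⇒ (Wittig, side-chain C2'=C3') aldehyde 10 + ylide 13; 10 ⇒ half-ester 8 ⇒ (esterase, choice of enantiomer) racemic C2 diester 7.
- 7 ⇒ (two exocyclic bonds, C3–CH2 and C5–CH2, twofold peroxycarbenium alkylation) bis-ketal 4 + 2 × ketene silyl acetal 5 (bought as the TBS acetal, sturdier than the TMS one; the silyl group is lost). 4 ⇒ diol 3 ⇒ acetylacetone 1 + H2O2 2.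
- Ring order: the only ring, the 1,2-dioxolane, is closed first (step 1); all later steps work on its substituents.

Key step: step 3

Assumption: the enantiomer preference of the esterase cannot be foreseen. The route is written for faster hydrolysis of the (3R,5R)-diester, with the configuration of 8 to be confirmed (e.g. X-ray of an amine salt) before going on. If the (3S,5S)-diester reacts faster, the recovered (3R,5R)-diester is mono-saponified (1 equiv NaOH, THF/H2O, 0 °C) to the same compound 8.

**Route**

Step 1
Reactants: 1 pentane-2,4-dione; 2 hydrogen peroxide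
Product: 3 3,5-dimethyl-1,2-dioxolane-3,5-diol (cis/trans mixture)
Conditions: 30% aq. H2O2 (1.0 equiv), 0 °C → rt; Et2O extraction, crystallisation (small scale, blast shield)
Reagents that add atoms: none
Why: Twofold peroxyhemiketalisation, in which H2O2 adds to one carbonyl and the hydroperoxide so formed closes onto the second carbonyl to give the known cyclic bis-hemiperketal; the configuration at the two carbinol carbons is of no consequence.

Step 2
Reactants: 3 3,5-dimethyl-1,2-dioxolane-3,5-diol
Product: 4 3,5-dimethoxy-3,5-dimethyl-1,2-dioxolane (cis/trans mixture)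
Conditions: MeOH, Amberlyst-15 (cat.), 3 Å MS, 0 °C → rt; filtration; handled as a solution, not concentrated to dryness
Reagents that add atoms: methanol, CO
Why: Acid-catalysed hemiperketal-to-perketal exchange (SN1 through ring peroxycarbenium ions stabilised by the neighbouring peroxy oxygen), the reaction type by which 3-hydroxy-1,2-dioxolanes are turned into 3-alkoxy-1,2-dioxolanes; both ketal centres are erased later, so the isomer mixture is used as such.

Step 3
Reactants: 4 3,5-dimethoxy-3,5-dimethyl-1,2-dioxolane; 5 tert-butyl[(1-methoxyethenyl)oxy]dimethylsilane (3 equiv)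
Product: 7 dimethyl 2,2'-[(3R,5R)-3,5-dimethyl-1,2-dioxolane-3,5-diyl]diacetate (racemic trans diester), via mono-ketal mono-ester 6 (not isolated)
Conditions: TMSOTf (0.3 equiv), CH2Cl2, −78 → −40 °C; Et3N quench; chromatography to remove any cis (meso) diester
Reagents that add atoms: none
Why: The silyl triflate removes one methoxy group as its silyl ether and leaves a planar ring peroxycarbenium ion, which the ketene silyl acetal captures in a Mukaiyama-type addition that returns silyl triflate, giving 6; the second ketal is then ionised and captured in the same way. The closest known reaction type is the Lewis-acid substitution of 3-alkoxy-1,2-dioxolanes by silyl ketene acetals through peroxycarbenium ions (and the silyl-triflate-catalysed coupling of acetals with silyl enolates), used here twice on one ring. No ring is closed: the dioxolane is present beforehand and both new bonds (C3–CH2 and C5–CH2) are exocyclic. The first new quaternary centre needs no control, since the only other centre at that stage is the remaining ketal carbon, which is erased by the second ionisation; the second centre is set relative to the first by attack anti to the CH2CO2Me arm, whose carbonyl oxygen is expected to bridge to the cationic carbon on its own face (six-membered cyclic dioxocarbenium ion C5–O=C–CH2–C3–C4), so the two arms and hence the two methyls should end trans. The step needs the trans (C2) diester over the cis (meso) one, which rests on this participation (helped by a non-chelating silyl Lewis acid, non-donor CH2Cl2 and low temperature) and on the steric bias of the arm over methyl; absolute configuration is not addressed here and the product is racemic.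

Step 4
Reactants: 7 dimethyl 2,2'-[(3R,5R)-3,5-dimethyl-1,2-dioxolane-3,5-diyl]diacetate (racemate)
Product: 8 2-[(3R,5R)-5-(2-methoxy-2-oxoethyl)-3,5-dimethyl-1,2-dioxolan-3-yl]acetic acid
Conditions: pig liver esterase, 0.1 M phosphate buffer pH 7, 10% DMSO, 25 °C, to ca. 50% conversion (chiral HPLC control); MTBE extraction at pH 8 (diester), then pH 3, EtOAc (acid)
Reagents that add atoms: water, O
Why: Esterase-catalysed ester hydrolysis used as a kinetic resolution: the enzyme accepts methyl esters of acetic acid arms on an oxygenated quaternary carbon (3-hydroxy-3-methylglutarate type), takes one enantiomer of the C2 diester faster, can give only one half-ester because the two arms are homotopic, and stops there because the anionic half-ester is a poor substrate; no stereocentre is formed, the absolute configuration of both centres is selected here.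

Step 5
Reactants: 8 2-[(3R,5R)-5-(2-methoxy-2-oxoethyl)-3,5-dimethyl-1,2-dioxolan-3-yl]acetic acid
Product: 9 methyl 2-[(3R,5S)-5-(2-hydroxyethyl)-3,5-dimethyl-1,2-dioxolan-3-yl]acetate
Conditions: BH3·THF (1.5 equiv), THF, −10 → 0 °C; then H2O
Reagents that add atoms: none
Why: Chemoselective borane reduction of a carboxylic acid (through the acyloxyborane) beside a methyl ester; tertiary dialkyl peroxides tolerate electrophilic boranes at 0 °C, and the stereocentres are untouched (the descriptor at C5 changes through CIP priorities only).

Step 6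
Reactants: 9 methyl 2-[(3R,5S)-5-(2-hydroxyethyl)-3,5-dimethyl-1,2-dioxolan-3-yl]acetate
Product: 10 methyl 2-[(3R,5R)-3,5-dimethyl-5-(2-oxoethyl)-1,2-dioxolan-3-yl]acetate
Conditions: Dess–Martin periodinane (1.2 equiv), CH2Cl2, 0 °C → rt; used at once
Reagents that add atoms: none
Why: Dess–Martin oxidation of a primary alcohol, run without added base because the β-peroxy aldehyde is sensitive to base and not to acetic acid; the O–O bond is inert to iodine(V).

Step 7
Reactants: 11 (8-bromooctyl)benzene
Product: 12 triphenyl(8-phenyloctyl)phosphonium bromide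
Conditions: PPh3, MeCN, reflux
Reagents that add atoms: triphenylphosphine, c1ccc(cc1)P(c1ccccc1)c1ccccc1
Why: SN2 quaternisation of triphenylphosphine by a primary alkyl bromide.

Step 8
Reactants: 10 methyl 2-[(3R,5R)-3,5-dimethyl-5-(2-oxoethyl)-1,2-dioxolan-3-yl]acetate; 12 triphenyl(8-phenyloctyl)phosphonium bromide
Product: 14 methyl 2-[(3R,5S)-3,5-dimethyl-5-[(2Z)-10-phenyldec-2-en-1-yl]-1,2-dioxolan-3-yl]acetate, via phosphonium ylide 13 (not isolated)
Conditions: 12 (1.3 equiv), NaHMDS (1.2 equiv), THF, 0 °C; then 10, −78 → 0 °C
Reagents that add atoms: none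
Why: Wittig olefination with a non-stabilised ylide (Z-selective through kinetic oxaphosphetane formation); the deficit of base relative to the salt leaves no free amide, and carbonyl addition at −78 °C should outrun enolisation of the aldehyde; the alkene geometry is irrelevant because the double bond is reduced next.

Step 9
Reactants: 14 methyl 2-[(3R,5S)-3,5-dimethyl-5-[(2Z)-10-phenyldec-2-en-1-yl]-1,2-dioxolan-3-yl]acetate
Product: 15 methyl 2-[(3R,5S)-3,5-dimethyl-5-(10-phenyldecyl)-1,2-dioxolan-3-yl]acetate
Conditions: dipotassium azodicarboxylate (excess, in portions), AcOH, MeOH/CH2Cl2, 0 °C → rt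
Reagents that add atoms: none
Why: Diimide reduction, in which HN=NH released by acid decarboxylation of the azodicarboxylate transfers H2 to the C=C in a concerted syn fashion and leaves the O–O bond, which catalytic hydrogenation would cleave, as well as the ester and the arene untouched.

Step 10
Reactants: 15 methyl 2-[(3R,5S)-3,5-dimethyl-5-(10-phenyldecyl)-1,2-dioxolan-3-yl]acetate
Product: 16 andavadoic acid, 2-[(3R,5S)-3,5-dimethyl-5-(10-phenyldecyl)-1,2-dioxolan-3-yl]acetic acid
Conditions: LiOH·H2O (3 equiv), THF/H2O, 0 °C → rt; then cold 1 M HCl to pH 3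
Reagents that add atoms: lithium hydroxide, [Li+].[OH-]
Why: Saponification (BAc2) of the methyl ester, the usual last step for 1,2-dioxolane-3-acetic acids; both peroxy carbons are quaternary, so Kornblum–DeLaMare fragmentation is impossible and no stereocentre can epimerise.

**Compound list**

1 | pentane-2,4-dione | CC(=O)CC(C)=O | starting material
2 | hydrogen peroxide | OO | starting material
3 | 3,5-dimethyl-1,2-dioxolane-3,5-diol (cis/trans) | CC1(O)CC(C)(O)OO1 | intermediate
4 | 3,5-dimethoxy-3,5-dimethyl-1,2-dioxolane (cis/trans) | COC1(C)CC(C)(OC)OO1 | intermediate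
5 | tert-butyl[(1-methoxyethenyl)oxy]dimethylsilane | C=C(OC)O[Si](C)(C)C(C)(C)C | starting material
6 | methyl 2-(5-methoxy-3,5-dimethyl-1,2-dioxolan-3-yl)acetate (isomer mixture, not isolated) | COC(=O)CC1(C)CC(C)(OC)OO1 | intermediate
7 | dimethyl 2,2'-[(3R,5R)-3,5-dimethyl-1,2-dioxolane-3,5-diyl]diacetate (racemate, drawn as 3R,5R) | C[C@]1(CC(=O)OC)C[C@](C)(CC(=O)OC)OO1 | intermediate
8 | 2-[(3R,5R)-5-(2-methoxy-2-oxoethyl)-3,5-dimethyl-1,2-dioxolan-3-yl]acetic acid | C[C@]1(CC(=O)O)C[C@](C)(CC(=O)OC)OO1 | intermediate
9 | methyl 2-[(3R,5S)-5-(2-hydroxyethyl)-3,5-dimethyl-1,2-dioxolan-3-yl]acetate | C[C@]1(CCO)C[C@](C)(CC(=O)OC)OO1 | intermediate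
10 | methyl 2-[(3R,5R)-3,5-dimethyl-5-(2-oxoethyl)-1,2-dioxolan-3-yl]acetate | C[C@]1(CC=O)C[C@](C)(CC(=O)OC)OO1 | intermediate
11 | (8-bromooctyl)benzene | BrCCCCCCCCc1ccccc1 | starting material
12 | triphenyl(8-phenyloctyl)phosphonium bromide | [Br-].c1ccc(cc1)CCCCCCCC[P+](c1ccccc1)(c1ccccc1)c1ccccc1 | intermediate
13 | triphenyl(8-phenyloctylidene)-λ5-phosphane (ylide, not isolated) | C(CCCCCCCc1ccccc1)=P(c1ccccc1)(c1ccccc1)c1ccccc1 | intermediate
14 | methyl 2-[(3R,5S)-3,5-dimethyl-5-[(2Z)-10-phenyldec-2-en-1-yl]-1,2-dioxolan-3-yl]acetate | C[C@]1(C/C=C\CCCCCCCc2ccccc2)C[C@](C)(CC(=O)OC)OO1 | intermediate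
15 | methyl 2-[(3R,5S)-3,5-dimethyl-5-(10-phenyldecyl)-1,2-dioxolan-3-yl]acetate | C[C@]1(CCCCCCCCCCc2ccccc2)C[C@](C)(CC(=O)OC)OO1 | intermediate
16 | andavadoic acid, 2-[(3R,5S)-3,5-dimethyl-5-(10-phenyldecyl)-1,2-dioxolan-3-yl]acetic acid | C[C@]1(CCCCCCCCCCc2ccccc2)C[C@](C)(CC(=O)O)OO1 | target

**Count**

Total step count: 10. Longest linear sequence: 9 steps (1–6, 8–10); step 7 is a one-step side branch.

**Steps most likely to fail**

1. Step 3. Once the first ester arm is on the ring, the second substitution may stall, or the bridged dioxocarbenium ion may lose its O-methyl group and end as a bicyclic lactone. The anti preference of the second capture may also be low, so that much meso diester forms. The two diesters should be told apart by the ring CH2 at C4, whose protons are equivalent in the C2 isomer and diastereotopic in the meso isomer.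
Fallback, from 4 back to 7: the carboxyl carbons are brought in as allyl groups, which carry no carbonyl that could trap the cation. Twofold Hosomi–Sakurai allylation of 4 (allyltrimethylsilane, TMSOTf, CH2Cl2, −78 °C) and separation from the cis isomer should give racemic trans-3,5-dimethyl-3,5-di(prop-2-en-1-yl)-1,2-dioxolane F1. Ozonolysis (O3, CH2Cl2/MeOH, −78 °C; Me2S) should give 2,2'-(trans-3,5-dimethyl-1,2-dioxolane-3,5-diyl)diacetaldehyde F2. Pinnick oxidation (NaClO2, NaH2PO4, 2-methyl-2-butene, t-BuOH/H2O) should give 2,2'-(trans-3,5-dimethyl-1,2-dioxolane-3,5-diyl)diacetic acid F3, and TMSCHN2 in MeOH/toluene returns to 7. In this variant the cis/trans ratio rests on sterics alone, and the isomers are separated at the diallyl stage or by crystallisation of the diacid.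

2. Step 4. The esterase may discriminate poorly between the enantiomers or turn over the hindered β-quaternary ester very slowly, so that 8 is reached with too low an enantiomeric purity.
Fallback, from racemic 7 back to 8: the racemate is resolved by preparative chromatography on a polysaccharide chiral stationary phase (HPLC or SFC). The (3R,5R)-diester is the same structure as 7, so no compound outside the list is made (F0). It is mono-saponified with one equivalent of aqueous NaOH in THF at 0 °C, which can give only one half-ester because the arms are homotopic; recovered diester is recycled. This gives 8.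

3. Step 8. The ylide may act as a base: enolisation of the β-peroxy aldehyde followed by E1cB expulsion of the peroxide oxygen would open the dioxolane in competition with olefination.
Fallback, from 9 back to 15: the polarity is reversed in a Julia–Kocienski olefination, which puts the carbanion one carbon further from the ring, where the peroxide oxygen is no longer β to it.
- Mitsunobu reaction of 9 with 1-phenyl-1H-tetrazole-5-thiol (PPh3/DIAD betaine preformed at 0 °C, so that free phosphine does not meet the peroxide) should give methyl 2-[(3R,5R)-3,5-dimethyl-5-[2-(1-phenyl-1H-tetrazol-5-ylsulfanyl)ethyl]-1,2-dioxolan-3-yl]acetate F4.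
- mCPBA (CH2Cl2, 0 °C) should give methyl 2-[(3R,5R)-3,5-dimethyl-5-[2-(1-phenyl-1H-tetrazol-5-ylsulfonyl)ethyl]-1,2-dioxolan-3-yl]acetate F5.
- The partner 8-phenyloctanal F6 is made from bromide 11 with trimethylamine N-oxide in DMSO (Kornblum-type oxidation).
- KHMDS is added to F5 and F6 in DME at −60 °C (Barbier mode), which should give methyl 2-[(3R,5S)-3,5-dimethyl-5-[(2E)-10-phenyldec-2-en-1-yl]-1,2-dioxolan-3-yl]acetate F7.
- Diimide reduction under the conditions of step 9 returns to 15.

Further compounds
F1 | step 3 | trans-3,5-dimethyl-3,5-di(prop-2-en-1-yl)-1,2-dioxolane (racemate, drawn as 3S,5S) | C[C@]1(CC=C)C[C@](C)(CC=C)OO1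
F2 | step 3 | 2,2'-(trans-3,5-dimethyl-1,2-dioxolane-3,5-diyl)diacetaldehyde (racemate, drawn as 3R,5R) | C[C@]1(CC=O)C[C@](C)(CC=O)OO1
F3 | step 3 | 2,2'-(trans-3,5-dimethyl-1,2-dioxolane-3,5-diyl)diacetic acid (racemate, drawn as 3R,5R) | C[C@]1(CC(=O)O)C[C@](C)(CC(=O)O)OO1
F0 | step 4 | none | none
F4 | step 8 | methyl 2-[(3R,5R)-3,5-dimethyl-5-[2-(1-phenyl-1H-tetrazol-5-ylsulfanyl)ethyl]-1,2-dioxolan-3-yl]acetate | C[C@]1(CCSc2nnnn2-c3ccccc3)C[C@](C)(CC(=O)OC)OO1
F5 | step 8 | methyl 2-[(3R,5R)-3,5-dimethyl-5-[2-(1-phenyl-1H-tetrazol-5-ylsulfonyl)ethyl]-1,2-dioxolan-3-yl]acetate | C[C@]1(CCS(=O)(=O)c2nnnn2-c3ccccc3)C[C@](C)(CC(=O)OC)OO1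
F6 | step 8 | 8-phenyloctanal | O=CCCCCCCCc1ccccc1
F7 | step 8 | methyl 2-[(3R,5S)-3,5-dimethyl-5-[(2E)-10-phenyldec-2-en-1-yl]-1,2-dioxolan-3-yl]acetate | C[C@]1(C/C=C/CCCCCCCc2ccccc2)C[C@](C)(CC(=O)OC)OO1
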